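**Plan**

1. Locants of the target (cyclohepta[b]furan-2-one): O1, C2(=O), C3(Me), C3a, C4(H2), C5(OH), C6(Me), C7(OH, butenoyl), C8(O-isobutyryl), C8a. In the bicyclic intermediates, bicycle C1/C2/C3/C4/C5/C6/C7 become target C3a/C4/C5/C6/C7/C8/C8a.
2. Retrosynthesis: the enone goes back to a C7 aldehyde (kept as a dioxolane) and C5–OH to a ketone. The lactone is cut at C3–C3a (intramolecular Michael addition of a malonate on O–C8a). C3a is then rejoined to the C7 oxygen as an oxygen bridge (retro-oxa-Michael). The resulting 8-oxabicyclo[3.2.1]octene is cut at C4–C3a and C6–C7 in one formal (4+3) event.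
3. Enabling feature: in the cycloheptane, the three-carbon unit C4–C5(O)–C6 with its central oxygen is joined at both ends to the four-carbon unit C3a–C8a–C8–C7, and the terminus C7 is a tertiary carbinol. That is the pattern a furan (oxygen bridging its two α-carbons) gives with an oxyallyl-type partner. The partner here is a 2-siloxyvinyl rhodium carbenoid; its ester later steers methylation, bridge opening and conjugate addition and is then removed.
4. Forward order: furan + siloxyvinyl diazoacetate give the seven-membered carbocycle with its oxygen bridge (step 3). Then come the C6 methyl, the exo-diol, inversion at C8 by oxidation/reduction, bridge opening with lactone closure (step 11), decarboxylations, the side chain and the C5 reduction.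
5. Stereochemistry: the bridgeheads (C7, C3a) come from the chiral dirhodium catalyst. C6–Me, C8a–O and C8–O come from exo-face attack on the rigid bicycle. C3a–C3 is set by the tethered Michael addition, C3 by convex-face protonation, and C5–OH by hydride delivery from the C7 hydroxyl.

Key step: step 3

Assumption: Rh2(S-PTAD)4 is taken to give the (1S,5S) adduct 6; if it gives the antipode, Rh2(R-PTAD)4 is used and nothing else changes.
Remark: "exo" means on the face of the oxygen bridge. Compounds 11–20 are epimer mixtures at the malonate carbon (16–19 also at the keto ester carbon), and 24 and 25 at the side-chain carbinol; all these centres are removed in steps 12 and 16.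

**Route**

Step 1
Reactants: 1 benzyl 3-oxobutanoate
Product: 2 benzyl 2-diazo-3-oxobutanoate
Conditions: p-ABSA, Et3N, MeCN, 0 °C to rt
Reagents that add atoms: 4-acetamidobenzenesulfonyl azide, CC(=O)Nc1ccc(cc1)S(=O)(=O)N=[N+]=[N-]
Why: Regitz diazo transfer to the doubly activated methylene; no stereocentre is formed.

Step 2
Reactants: 2 benzyl 2-diazo-3-oxobutanoate
Product: 3 benzyl 3-[(tert-butyldimethylsilyl)oxy]-2-diazobut-3-enoate
Conditions: TBSOTf, Et3N, CH2Cl2, 0 °C
Reagents that add atoms: tert-butyldimethylsilyl trifluoromethanesulfonate, CC(C)(C)[Si](C)(C)OS(=O)(=O)C(F)(F)F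
Why: Soft enolisation and O-silylation of the methyl ketone should give the 2-siloxyvinyl diazoacetate, the precursor of a donor/acceptor carbenoid; no stereocentre is formed.

Step 3
Reactants: 3 benzyl 3-[(tert-butyldimethylsilyl)oxy]-2-diazobut-3-enoate; 4 2-(furan-2-yl)-1,3-dioxolane
Product: 6 benzyl (1S,5S)-3-[(tert-butyldimethylsilyl)oxy]-5-(1,3-dioxolan-2-yl)-8-oxabicyclo[3.2.1]octa-2,6-diene-2-carboxylate, via cis-divinylcyclopropane 5 (not isolated)
Conditions: Rh2(S-PTAD)4 (dirhodium tetrakis[(S)-(1-adamantyl)(N-phthalimido)acetate], 1 mol %), 4 (3 equiv), hexanes, slow addition of 3, −20 °C to rt, then 50 °C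
Reagents that add atoms: none
Why: The rhodium vinylcarbenoid from 3 adds to the unsubstituted C4=C5 bond of furan 4 (loss of aromaticity) to give cis-divinylcyclopropane 5; its Cope rearrangement breaks the cyclopropane bond to the furan β-carbon and joins the vinyl CH2 to the acetal-bearing α-carbon, so the ester-bearing carbon (future C4) ends on furan C5 (future C3a) and the CH2 (future C6) on furan C2 (future C7), with the furan oxygen as a one-atom bridge. The closest known reaction type is the rhodium-catalysed tandem cyclopropanation/Cope rearrangement (formal (4+3) cycloaddition) of 2-siloxyvinyldiazoacetates with furans and N-acylpyrroles under chiral dirhodium tetracarboxylate catalysis. The three-membered ring closes by concerted (2+1) carbenoid addition and the seven-membered carbocycle by a [3,3]-sigmatropic shift through a boat transition state; neither is an exo or endo cyclisation. Both bridgehead centres are set together by the face of the furan that the chiral carboxylate ligands expose to the carbenoid, and their mutual relation is fixed by the bridge. The step needs attack at the 4,5-bond, the cis (endo-vinyl) cyclopropane and no zwitterionic opening of the furan: the acetal shields and deactivates the 2,3-bond and is not a π-donor, donor/acceptor carbenoids place the vinyl group cis to the ring, and a hydrocarbon solvent disfavours charged intermediates.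

Step 4
Reactants: 6 benzyl (1S,5S)-3-[(tert-butyldimethylsilyl)oxy]-5-(1,3-dioxolan-2-yl)-8-oxabicyclo[3.2.1]octa-2,6-diene-2-carboxylate
Product: 7 benzyl 3-[(tert-butyldimethylsilyl)oxy]-5-(1,3-dioxolan-2-yl)-4-exo-methyl-8-oxabicyclo[3.2.1]octa-2,6-diene-2-carboxylate (bridgeheads as in 6)
Conditions: LiN(iPr)2, THF/DMPU, −78 °C; MeI, −78 °C
Reagents that add atoms: iodomethane, CI
Why: Deprotonation at C4 gives the extended dienolate of the β-siloxy enoate, which should be methylated at its γ-terminus (vinylogous alkylation, as for β-silyloxycrotonate dienolates and acetoacetate dianions; the α-carbon is fully substituted) from the exo face, because the endo face lies over the C6=C7 bridge, so the methyl ends cis to the oxygen bridge.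

Step 5
Reactants: 7 benzyl 3-[(tert-butyldimethylsilyl)oxy]-5-(1,3-dioxolan-2-yl)-4-exo-methyl-8-oxabicyclo[3.2.1]octa-2,6-diene-2-carboxylate
Product: 8 benzyl 3-[(tert-butyldimethylsilyl)oxy]-5-(1,3-dioxolan-2-yl)-6-exo,7-exo-dihydroxy-4-exo-methyl-8-oxabicyclo[3.2.1]oct-2-ene-2-carboxylate
Conditions: OsO4 (2 mol %), NMO, acetone/H2O, 0 °C to rt
Reagents that add atoms: N-methylmorpholine N-oxide, C[N+]1([O-])CCOCC1; water, O
Why: Upjohn dihydroxylation should take the strained disubstituted C6=C7 bond in preference to the tetrasubstituted push–pull enol ether and attack from the exo face, as is general for oxabicyclo[3.2.1]octenes, setting both carbinol centres cis to the oxygen bridge.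

Step 6
Reactants: 9 2,2,5-trimethyl-1,3-dioxane-4,6-dione; 10 benzyl alcohol
Product: 11 3-(benzyloxy)-2-methyl-3-oxopropanoic acid (racemic)
Conditions: toluene, 100 °C
Reagents that add atoms: none
Why: Alcoholysis of the Meldrum's acid derivative with loss of acetone gives the malonic half ester; its stereocentre is removed in step 12.

Step 7
Reactants: 8 benzyl 3-[(tert-butyldimethylsilyl)oxy]-5-(1,3-dioxolan-2-yl)-6-exo,7-exo-dihydroxy-4-exo-methyl-8-oxabicyclo[3.2.1]oct-2-ene-2-carboxylate; 11 3-(benzyloxy)-2-methyl-3-oxopropanoic acid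
Product: 12 benzyl 7-exo-{[3-(benzyloxy)-2-methyl-3-oxopropanoyl]oxy}-3-[(tert-butyldimethylsilyl)oxy]-5-(1,3-dioxolan-2-yl)-6-exo-hydroxy-4-exo-methyl-8-oxabicyclo[3.2.1]oct-2-ene-2-carboxylate
Conditions: EDC·HCl, DMAP (cat.), CH2Cl2, −20 to 0 °C
Reagents that add atoms: none
Why: Steglich-type carbodiimide esterification should acylate the C7 hydroxyl, which sits next to the unsubstituted bridgehead, in preference to the C6 hydroxyl, which is gauche to the dioxolane on the quaternary bridgehead; no ring stereocentre changes.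

Step 8
Reactants: 12 benzyl 7-exo-{[3-(benzyloxy)-2-methyl-3-oxopropanoyl]oxy}-3-[(tert-butyldimethylsilyl)oxy]-5-(1,3-dioxolan-2-yl)-6-exo-hydroxy-4-exo-methyl-8-oxabicyclo[3.2.1]oct-2-ene-2-carboxylate
Product: 13 benzyl 7-exo-{[3-(benzyloxy)-2-methyl-3-oxopropanoyl]oxy}-3-[(tert-butyldimethylsilyl)oxy]-5-(1,3-dioxolan-2-yl)-4-exo-methyl-6-oxo-8-oxabicyclo[3.2.1]oct-2-ene-2-carboxylate
Conditions: Dess–Martin periodinane, CH2Cl2, 0 °C to rt
Reagents that add atoms: none
Why: Dess–Martin oxidation of the remaining secondary alcohol under near-neutral conditions should leave the α-acyloxy centre C7 untouched.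

Step 9
Reactants: 13 benzyl 7-exo-{[3-(benzyloxy)-2-methyl-3-oxopropanoyl]oxy}-3-[(tert-butyldimethylsilyl)oxy]-5-(1,3-dioxolan-2-yl)-4-exo-methyl-6-oxo-8-oxabicyclo[3.2.1]oct-2-ene-2-carboxylate
Product: 14 benzyl 7-exo-{[3-(benzyloxy)-2-methyl-3-oxopropanoyl]oxy}-3-[(tert-butyldimethylsilyl)oxy]-5-(1,3-dioxolan-2-yl)-6-endo-hydroxy-4-exo-methyl-8-oxabicyclo[3.2.1]oct-2-ene-2-carboxylate
Conditions: NaBH4, MeOH/CH2Cl2, −78 °C
Reagents that add atoms: none
Why: Borohydride should attack the bicyclic ketone from the open exo face (the endo face lies under the three-carbon bridge), giving the endo alcohol, i.e. net inversion at C6 so that this oxygen is trans to the bridge and to the C7 ester; esters and the silyl enol ether are inert.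

Step 10
Reactants: 14 benzyl 7-exo-{[3-(benzyloxy)-2-methyl-3-oxopropanoyl]oxy}-3-[(tert-butyldimethylsilyl)oxy]-5-(1,3-dioxolan-2-yl)-6-endo-hydroxy-4-exo-methyl-8-oxabicyclo[3.2.1]oct-2-ene-2-carboxylate
Product: 15 benzyl 7-exo-{[3-(benzyloxy)-2-methyl-3-oxopropanoyl]oxy}-3-[(tert-butyldimethylsilyl)oxy]-5-(1,3-dioxolan-2-yl)-4-exo-methyl-6-endo-[(2-methylpropanoyl)oxy]-8-oxabicyclo[3.2.1]oct-2-ene-2-carboxylate
Conditions: (iPrCO)2O, DMAP, Et3N, CH2Cl2, rt to 40 °C
Reagents that add atoms: 2-methylpropanoic anhydride, CC(C)C(=O)OC(=O)C(C)C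
Why: DMAP-catalysed acylation installs the isobutyrate with retention at the inverted carbinol centre.

Step 11
Reactants: 15 benzyl 7-exo-{[3-(benzyloxy)-2-methyl-3-oxopropanoyl]oxy}-3-[(tert-butyldimethylsilyl)oxy]-5-(1,3-dioxolan-2-yl)-4-exo-methyl-6-endo-[(2-methylpropanoyl)oxy]-8-oxabicyclo[3.2.1]oct-2-ene-2-carboxylate
Product: 18 dibenzyl 7-(1,3-dioxolan-2-yl)-7-hydroxy-3,6-dimethyl-8-[(2-methylpropanoyl)oxy]-2,5-dioxooctahydro-2H-cyclohepta[b]furan-3,4-dicarboxylate (C3a/C6/C7/C8/C8a as in the target), via bicyclic keto ester 16 (not isolated), via ring-opened alkylidene keto ester 17 (not isolated)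
Conditions: Bu4NF, THF, 0 °C; then DBU, 0 °C to rt; AcOH quench
Reagents that add atoms: none
Why: Fluoride releases the β-keto ester enolate, which expels the bridging oxygen from the bridgehead β to it (E1cB, retro-oxa-Michael; the only oxygen β to this enolate) to leave the tertiary alkoxide and an alkylidene keto ester; the tethered methylmalonate then closes the γ-lactone by 5-exo-trig Michael addition on the face of its own C–O bond, which sets the cis ring fusion and gives a stabilised keto ester enolate that should pull the sequence forward.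

Step 12
Reactants: 18 dibenzyl 7-(1,3-dioxolan-2-yl)-7-hydroxy-3,6-dimethyl-8-[(2-methylpropanoyl)oxy]-2,5-dioxooctahydro-2H-cyclohepta[b]furan-3,4-dicarboxylate
Product: 21 7-(1,3-dioxolan-2-yl)-7-hydroxy-3,6-dimethyl-2,5-dioxooctahydro-2H-cyclohepta[b]furan-8-yl 2-methylpropanoate (C3/C3a/C6/C7/C8/C8a as in the target), via dicarboxylic acid 19 (not isolated), via keto acid 20 (not isolated)
Conditions: H2 (1 atm), Pd/C, EtOAc, rt; filtration; Cu2O (cat.), MeCN, 70 °C
Reagents that add atoms: none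
Why: Hydrogenolysis frees both acids; the β-keto acid should lose CO2 at room temperature and the malonic half acid on mild Cu2O-catalysed heating, and the resulting lactone enol should be protonated on the convex face, anti to the C4 methylene on the neighbouring ring-fusion carbon, placing the C3 methyl on the concave face as in the target.

Step 13
Reactants: 21 7-(1,3-dioxolan-2-yl)-7-hydroxy-3,6-dimethyl-2,5-dioxooctahydro-2H-cyclohepta[b]furan-8-yl 2-methylpropanoate
Product: 22 7-formyl-7-hydroxy-3,6-dimethyl-2,5-dioxooctahydro-2H-cyclohepta[b]furan-8-yl 2-methylpropanoate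
Conditions: HCl (1 M), THF/H2O, 40 °C
Reagents that add atoms: water, O
Why: Acid hydrolysis of the dioxolane should free the α-hydroxy aldehyde without touching the lactone, the ester or any stereocentre; the aldehyde is used at once.

Step 14
Reactants: 22 7-formyl-7-hydroxy-3,6-dimethyl-2,5-dioxooctahydro-2H-cyclohepta[b]furan-8-yl 2-methylpropanoate; 23 (E)-1-bromoprop-1-ene
Product: 24 7-hydroxy-7-[(2E)-1-hydroxybut-2-en-1-yl]-3,6-dimethyl-2,5-dioxooctahydro-2H-cyclohepta[b]furan-8-yl 2-methylpropanoate (carbinol epimers)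
Conditions: CrCl2, NiCl2 (cat.), DMF, rt
Reagents that add atoms: none
Why: Nozaki–Hiyama–Kishi coupling: the alkenylchromium reagent should add only to the aldehyde in the presence of ketone, lactone and ester, with retention of the E geometry; the new carbinol centre forms as a mixture and is removed in step 16.

Step 15
Reactants: 24 7-hydroxy-7-[(2E)-1-hydroxybut-2-en-1-yl]-3,6-dimethyl-2,5-dioxooctahydro-2H-cyclohepta[b]furan-8-yl 2-methylpropanoate
Product: 25 5,7-dihydroxy-7-[(2E)-1-hydroxybut-2-en-1-yl]-3,6-dimethyl-2-oxooctahydro-2H-cyclohepta[b]furan-8-yl 2-methylpropanoate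
Conditions: Me4NBH(OAc)3, MeCN/AcOH, −30 to 0 °C
Reagents that add atoms: none
Why: Evans–Saksena hydroxyl-directed reduction: boron bound to the tertiary C7 hydroxyl (β to the ketone) should deliver hydride to its own face of the C5 carbonyl, giving the 1,3-anti (trans) diol, i.e. the C5 configuration of the target.

Step 16
Reactants: 25 5,7-dihydroxy-7-[(2E)-1-hydroxybut-2-en-1-yl]-3,6-dimethyl-2-oxooctahydro-2H-cyclohepta[b]furan-8-yl 2-methylpropanoate
Product: 26 (3R,3aS,5R,6S,7S,8S,8aR)-7-[(2E)-but-2-enoyl]-5,7-dihydroxy-3,6-dimethyl-2-oxooctahydro-2H-cyclohepta[b]furan-8-yl 2-methylpropanoate (CNP0268641.1)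
Conditions: MnO2, CH2Cl2, rt
Reagents that add atoms: none
Why: Activated MnO2 should oxidise only the allylic alcohol, converging both carbinol epimers on the E-enone and leaving the saturated C5 alcohol and the tertiary alcohol untouched.

**Compound list**

1 | benzyl 3-oxobutanoate | CC(=O)CC(=O)OCc1ccccc1 | starting material
2 | benzyl 2-diazo-3-oxobutanoate | CC(=O)C(=[N+]=[N-])C(=O)OCc1ccccc1 | intermediate
3 | benzyl 3-[(tert-butyldimethylsilyl)oxy]-2-diazobut-3-enoate | C=C(O[Si](C)(C)C(C)(C)C)C(=[N+]=[N-])C(=O)OCc1ccccc1 | intermediate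
4 | 2-(furan-2-yl)-1,3-dioxolane | C1COC(O1)c1ccco1 | starting material
5 | benzyl 6-{1-[(tert-butyldimethylsilyl)oxy]ethenyl}-3-(1,3-dioxolan-2-yl)-2-oxabicyclo[3.1.0]hex-3-ene-6-carboxylate, siloxyvinyl group cis to the dihydrofuran ring | C=C(O[Si](C)(C)C(C)(C)C)[C@]1(C(=O)OCc2ccccc2)[C@@H]2C=C(C3OCCO3)O[C@H]12 | intermediate (not isolated)
6 | benzyl (1S,5S)-3-[(tert-butyldimethylsilyl)oxy]-5-(1,3-dioxolan-2-yl)-8-oxabicyclo[3.2.1]octa-2,6-diene-2-carboxylate | [C@]12(C3OCCO3)CC(O[Si](C)(C)C(C)(C)C)=C(C(=O)OCc3ccccc3)[C@@H](O2)C=C1 | intermediate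
7 | 4-exo-methyl derivative of 6 (methyl cis to the oxygen bridge) | [C@]12(C3OCCO3)[C@@H](C)C(O[Si](C)(C)C(C)(C)C)=C(C(=O)OCc3ccccc3)[C@@H](O2)C=C1 | intermediate
8 | 6-exo,7-exo-diol of 7 | [C@]12(C3OCCO3)[C@@H](C)C(O[Si](C)(C)C(C)(C)C)=C(C(=O)OCc3ccccc3)[C@@H](O2)[C@@H](O)[C@H]1O | intermediate
9 | 2,2,5-trimethyl-1,3-dioxane-4,6-dione | CC1C(=O)OC(C)(C)OC1=O | starting material
10 | benzyl alcohol | OCc1ccccc1 | starting material
11 | 3-(benzyloxy)-2-methyl-3-oxopropanoic acid (racemic) | CC(C(=O)O)C(=O)OCc1ccccc1 | intermediate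
12 | 7-O-(benzyl methylmalonyl) ester of diol 8, 6-exo-hydroxyl free | [C@]12(C3OCCO3)[C@@H](C)C(O[Si](C)(C)C(C)(C)C)=C(C(=O)OCc3ccccc3)[C@@H](O2)[C@@H](OC(=O)C(C)C(=O)OCc3ccccc3)[C@H]1O | intermediate
13 | 6-ketone from 12 | [C@]12(C3OCCO3)[C@@H](C)C(O[Si](C)(C)C(C)(C)C)=C(C(=O)OCc3ccccc3)[C@@H](O2)[C@@H](OC(=O)C(C)C(=O)OCc3ccccc3)C1=O | intermediate
14 | 6-endo-alcohol from 13 | [C@]12(C3OCCO3)[C@@H](C)C(O[Si](C)(C)C(C)(C)C)=C(C(=O)OCc3ccccc3)[C@@H](O2)[C@@H](OC(=O)C(C)C(=O)OCc3ccccc3)[C@@H]1O | intermediate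
15 | 6-endo-isobutyrate of 14 | [C@]12(C3OCCO3)[C@@H](C)C(O[Si](C)(C)C(C)(C)C)=C(C(=O)OCc3ccccc3)[C@@H](O2)[C@@H](OC(=O)C(C)C(=O)OCc3ccccc3)[C@@H]1OC(=O)C(C)C | intermediate
16 | benzyl 7-exo-{[3-(benzyloxy)-2-methyl-3-oxopropanoyl]oxy}-5-(1,3-dioxolan-2-yl)-4-exo-methyl-6-endo-[(2-methylpropanoyl)oxy]-3-oxo-8-oxabicyclo[3.2.1]octane-2-carboxylate | [C@]12(C3OCCO3)[C@@H](C)C(=O)C(C(=O)OCc3ccccc3)[C@@H](O2)[C@@H](OC(=O)C(C)C(=O)OCc3ccccc3)[C@@H]1OC(=O)C(C)C | intermediate (not isolated)
17 | benzyl 3-{[3-(benzyloxy)-2-methyl-3-oxopropanoyl]oxy}-5-(1,3-dioxolan-2-yl)-5-hydroxy-6-methyl-4-[(2-methylpropanoyl)oxy]-7-oxocyclohept-1-ene-1-carboxylate | O[C@@]1(C2OCCO2)[C@@H](C)C(=O)C(C(=O)OCc2ccccc2)=C[C@@H](OC(=O)C(C)C(=O)OCc2ccccc2)[C@@H]1OC(=O)C(C)C | intermediate (not isolated)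
18 | dibenzyl 7-(1,3-dioxolan-2-yl)-7-hydroxy-3,6-dimethyl-8-[(2-methylpropanoyl)oxy]-2,5-dioxooctahydro-2H-cyclohepta[b]furan-3,4-dicarboxylate, cis-fused, epimers at C3 and C4 | O[C@@]1(C2OCCO2)[C@@H](C)C(=O)C(C(=O)OCc2ccccc2)[C@@H]3[C@@H](OC(=O)C3(C)C(=O)OCc2ccccc2)[C@@H]1OC(=O)C(C)C | intermediate
19 | dicarboxylic acid from 18 | O[C@@]1(C2OCCO2)[C@@H](C)C(=O)C(C(=O)O)[C@@H]3[C@@H](OC(=O)C3(C)C(=O)O)[C@@H]1OC(=O)C(C)C | intermediate (not isolated)
20 | 7-(1,3-dioxolan-2-yl)-7-hydroxy-3,6-dimethyl-8-[(2-methylpropanoyl)oxy]-2,5-dioxooctahydro-2H-cyclohepta[b]furan-3-carboxylic acid | O[C@@]1(C2OCCO2)[C@@H](C)C(=O)C[C@@H]3[C@@H](OC(=O)C3(C)C(=O)O)[C@@H]1OC(=O)C(C)C | intermediate (not isolated)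
21 | 7-(1,3-dioxolan-2-yl)-7-hydroxy-3,6-dimethyl-2,5-dioxooctahydro-2H-cyclohepta[b]furan-8-yl 2-methylpropanoate, stereocentres as in the target | O[C@@]1(C2OCCO2)[C@@H](C)C(=O)C[C@@H]3[C@@H](OC(=O)[C@@H]3C)[C@@H]1OC(=O)C(C)C | intermediate
22 | 7-formyl-7-hydroxy-3,6-dimethyl-2,5-dioxooctahydro-2H-cyclohepta[b]furan-8-yl 2-methylpropanoate | O[C@@]1(C=O)[C@@H](C)C(=O)C[C@@H]3[C@@H](OC(=O)[C@@H]3C)[C@@H]1OC(=O)C(C)C | intermediate
23 | (E)-1-bromoprop-1-ene | C/C=C/Br | starting material
24 | 7-hydroxy-7-[(2E)-1-hydroxybut-2-en-1-yl]-3,6-dimethyl-2,5-dioxooctahydro-2H-cyclohepta[b]furan-8-yl 2-methylpropanoate, carbinol epimers | O[C@@]1(C(O)/C=C/C)[C@@H](C)C(=O)C[C@@H]3[C@@H](OC(=O)[C@@H]3C)[C@@H]1OC(=O)C(C)C | intermediate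
25 | 5,7-dihydroxy-7-[(2E)-1-hydroxybut-2-en-1-yl]-3,6-dimethyl-2-oxooctahydro-2H-cyclohepta[b]furan-8-yl 2-methylpropanoate, carbinol epimers | O[C@@]1(C(O)/C=C/C)[C@@H](C)[C@H](O)C[C@@H]3[C@@H](OC(=O)[C@@H]3C)[C@@H]1OC(=O)C(C)C | intermediate
26 | (3R,3aS,5R,6S,7S,8S,8aR)-7-[(2E)-but-2-enoyl]-5,7-dihydroxy-3,6-dimethyl-2-oxooctahydro-2H-cyclohepta[b]furan-8-yl 2-methylpropanoate | C/C=C/C(=O)[C@]1(O)[C@@H](C)[C@H](O)C[C@@H]2[C@@H](OC(=O)[C@@H]2C)[C@@H]1OC(=O)C(C)C | target

**Step count**

Total: 16 steps. Longest linear sequence: 15 steps (steps 1–5 and 7–16; step 6 is a one-step side branch).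

**Steps most likely to fail**

1. Step 11. The retro-oxa-Michael opening may stay on the side of the bicycle. The ring-opened alkylidene keto ester may also lose a neighbouring acyloxy group by vinylogous β-elimination, or pass an acyl group to the tertiary alkoxide, before the malonate closes. Fallback, from 15 back to 18: the two events are separated and the opening is made irreversible by silyl capture. Compound 15 is desilylated with HF·pyridine (THF, 0 °C) and the bicyclic keto ester 16 is isolated. It is opened with TMSOTf/Et3N (CH2Cl2, −78 to 0 °C), the silyl-triflate-mediated β-elimination established for 8-oxabicyclo[3.2.1]octan-3-ones, to the ring-opened alkylidene keto ester trimethylsilyl ether F1. Cs2CO3 (MeCN, 0 °C) then closes the lactone by Michael addition to the lactone trimethylsilyl ether F2, and citric acid in MeOH frees the tertiary alcohol 18.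

2. Step 4. The lithium dienolate may be alkylated at oxygen or at the α-carbon, or may expel the bridging oxygen from the neighbouring bridgehead before it meets iodomethane; the facial preference could also be eroded. Fallback, from 6 back to 7: Huckin–Weiler dianion chemistry on the free keto ester. Bu4NF/AcOH (THF, 0 °C) gives the bicyclic keto ester F3. NaH and then LiN(iPr)2 (THF, 0 to −78 °C) form the dianion, which is methylated by MeI at the γ-carbon from the exo face to the methylated keto ester F4. TBSOTf/Et3N (CH2Cl2, 0 °C) restores the silyl enol ether 7.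

3. Step 12. Protonation of the lactone enol formed on loss of CO2 may show poor facial selectivity, or the heating may epimerise the methyl-bearing carbon next to the ketone. Fallback, from 18 back to 21: radical instead of polar replacement of the carboxyl group (Barton decarboxylation). Hydrogenolysis as in step 12 but without heating gives keto acid 20, which is isolated. It is converted with 1-hydroxypyridine-2(1H)-thione and DCC (CH2Cl2, 0 °C, dark) into the thiohydroxamate ester F5. Photolysis (visible light, 0 °C) with tert-butyl thiol lets the bulky thiol transfer hydrogen to the α-lactone radical on the convex face, giving 21.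

**Further compounds**

F1 | step 11 | benzyl 3-{[3-(benzyloxy)-2-methyl-3-oxopropanoyl]oxy}-5-(1,3-dioxolan-2-yl)-6-methyl-4-[(2-methylpropanoyl)oxy]-7-oxo-5-[(trimethylsilyl)oxy]cyclohept-1-ene-1-carboxylate | C[Si](C)(C)O[C@@]1(C2OCCO2)[C@@H](C)C(=O)C(C(=O)OCc2ccccc2)=C[C@@H](OC(=O)C(C)C(=O)OCc2ccccc2)[C@@H]1OC(=O)C(C)C
F2 | step 11 | 7-O-trimethylsilyl ether of 18 | C[Si](C)(C)O[C@@]1(C2OCCO2)[C@@H](C)C(=O)C(C(=O)OCc2ccccc2)[C@@H]3[C@@H](OC(=O)C3(C)C(=O)OCc2ccccc2)[C@@H]1OC(=O)C(C)C
F3 | step 4 | benzyl 5-(1,3-dioxolan-2-yl)-3-oxo-8-oxabicyclo[3.2.1]oct-6-ene-2-carboxylate (bridgeheads as in 6) | [C@]12(C3OCCO3)CC(=O)C(C(=O)OCc3ccccc3)[C@@H](O2)C=C1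
F4 | step 4 | benzyl 5-(1,3-dioxolan-2-yl)-4-exo-methyl-3-oxo-8-oxabicyclo[3.2.1]oct-6-ene-2-carboxylate (bridgeheads as in 6) | [C@]12(C3OCCO3)[C@@H](C)C(=O)C(C(=O)OCc3ccccc3)[C@@H](O2)C=C1
F5 | step 12 | 2-thioxopyridin-1(2H)-yl ester of acid 20 | O[C@@]1(C2OCCO2)[C@@H](C)C(=O)C[C@@H]3[C@@H](OC(=O)C3(C)C(=O)ON2C=CC=CC2=S)[C@@H]1OC(=O)C(C)C
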